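**Plan**

1. The retrosynthesis first cuts both C–C bonds of the CH2 bridge (ring A C1–CH2 and CH2–C3 of the pyrone), giving acylphloroglucinol methyl ether 27, pyrone 33 and a one-carbon iminium salt.
2. Ring A is the benzene ring: C1 bridge carbon, C2 OH, C3 acyl, C4 OH, C5 prenyl, C6 OMe. It carries oxygen on C2, C4 and C6, and each of these oxygens can be given its own origin: a cyclobutenone carbonyl (C2), the enol ether of that cyclobutenone (C6) and a siloxyalkyne (C4). Ring A is therefore cut at C2–C3, C4–C5 and C1–C2.
3. Forward: cyclobutenone 7 (two steps) and siloxyalkyne 18 (five steps) are heated together to close ring A in step 8. The carbinol is then unmasked and oxidised and the phenols freed. The pyrone (ring B, closed by lactonisation in step 14) is joined through the methylene bridge last.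
4. Stereochemistry: the single stereocentre comes from (R)-2-methylbutanoic acid. It sits beside a silyl-protected carbinol during the thermal step and beside the ketone only from step 11 on, under buffered conditions.

Key step: step 8

Assumption: the carbinol carbon made in step 5 is carried as a mixture of both epimers up to compound 25, which is harmless because step 11 turns it into the ketone carbon; (R)-2-methylbutanoic acid is taken as purchased in enantiopure form.

**Route**

Step 1
Reactants: 1 chloroacetaldehyde dimethyl acetal; 2 1-bromo-3-methylbut-2-ene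
Product: 4 1-methoxy-5-methylhex-4-en-1-yne, via lithium methoxyacetylide 3 (not isolated)
Conditions: LiNEt2 (3.1 equiv, from Et2NH and n-BuLi), THF, −78 to 0 °C; then 2 (1.3 equiv), DMPU, −78 °C to rt
Reagents that add atoms: none
Why: The lithium amide removes methanol and then HCl from the chloroacetal and deprotonates the methoxyacetylene formed (the usual amide-base route to alkoxyacetylides), and the acetylide carbon is then alkylated at the primary carbon of the allylic bromide in an SN2 reaction helped by the dipolar cosolvent.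

Step 2
Reactants: 4 1-methoxy-5-methylhex-4-en-1-yne; 5 acetone
Product: 7 3-methoxy-2-(3-methylbut-2-enyl)cyclobut-2-en-1-one, via ketene 6 (not isolated)
Conditions: 5 pyrolysed in a ketene generator, gas stream passed into 4, CH2Cl2, 0 °C to rt
Reagents that add atoms: none
Why: This is the classical [2+2] cycloaddition of ketene with a 1-alkoxyalkyne to a 3-alkoxycyclobutenone, in which the ynol ether carbon remote from oxygen attacks the ketene carbonyl carbon (prenyl on C2, methoxy on C3) and the isolated trisubstituted alkene is far less reactive towards ketene.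

Step 3
Reactants: 8 (R)-2-methylbutanoic acid
Product: 10 (2R)-N-methoxy-N,2-dimethylbutanamide, via acyl imidazole 9 (not isolated)
Conditions: 1,1'-carbonyldiimidazole, CH2Cl2, 0 °C to rt; then MeNHOMe·HCl, rt
Reagents that add atoms: N,O-dimethylhydroxylamine hydrochloride, CNOC.Cl
Why: Weinreb amide formation by aminolysis of the acyl imidazole involves neither a ketene-forming nor a strongly basic stage, so the α-stereocentre should be kept.

Step 4
Reactants: 10 (2R)-N-methoxy-N,2-dimethylbutanamide; 11 ethynylmagnesium bromide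
Product: 13 (4R)-4-methylhex-1-yn-3-one, via magnesium chelate 12 (not isolated)
Conditions: 11 (2.5 equiv), THF, 0 °C; inverse quench into cold 1 M HCl
Reagents that add atoms: none
Why: In this Weinreb ketone synthesis the chelated tetrahedral adduct blocks a second addition, and the cold acidic inverse quench protonates the released hydroxylamine so that it cannot add to the ynone in conjugate fashion and the α-stereocentre is not exposed to base.

Step 5
Reactants: 13 (4R)-4-methylhex-1-yn-3-one
Product: 14 (4R)-4-methylhex-1-yn-3-ol (both C3 epimers)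
Conditions: NaBH4, CeCl3·7H2O, MeOH, −78 to −40 °C
Reagents that add atoms: none
Why: Luche reduction gives fast 1,2-reduction of the ynone under nearly neutral conditions, so the adjacent (R) centre should not epimerise; the new carbinol centre is formed without control and is removed again in step 11.

Step 6
Reactants: 14 (4R)-4-methylhex-1-yn-3-ol
Product: 15 (4R)-4-methyl-3-(triethylsilyloxy)hex-1-yne
Conditions: Et3SiCl, imidazole, CH2Cl2, 0 °C to rt
Reagents that add atoms: chlorotriethylsilane, CC[Si](Cl)(CC)CC
Why: Standard silylation of a secondary alcohol; the triethylsilyl group is chosen because it survives base and heat yet can later be removed in the presence of aryl triisopropylsilyl ethers.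

Step 7
Reactants: 15 (4R)-4-methyl-3-(triethylsilyloxy)hex-1-yne
Product: 18 (4R)-4-methyl-3-(triethylsilyloxy)-1-(triisopropylsilyloxy)hex-1-yne, via lithium acetylide 16 (not isolated), via lithium ynolate 17 (not isolated)
Conditions: LiN(SiMe3)2 (2.2 equiv), THF, −78 °C; t-BuOOH (1.1 equiv, anhydrous in decane), −78 to 0 °C; then i-Pr3SiOTf (1.3 equiv), −78 °C to rt
Reagents that add atoms: tert-butyl hydroperoxide, CC(C)(C)OO; triisopropylsilyl trifluoromethanesulfonate, CC(C)[Si](C(C)C)(C(C)C)OS(=O)(=O)C(F)(F)F
Why: The lithium acetylide is oxidised by lithium tert-butyl peroxide to the lithium ynolate (the known acetylide-to-ynolate oxidation), and the bulky silyl triflate silylates the ynolate on oxygen to give the siloxyalkyne; the propargylic siloxy group is a poor leaving group and should not eliminate at these temperatures.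

Step 8
Reactants: 7 3-methoxy-2-(3-methylbut-2-enyl)cyclobut-2-en-1-one; 18 (4R)-4-methyl-3-(triethylsilyloxy)-1-(triisopropylsilyloxy)hex-1-yne
Product: 23 5-methoxy-4-(3-methylbut-2-enyl)-2-[(2R)-2-methyl-1-(triethylsilyloxy)butyl]-3-(triisopropylsilyloxy)phenol, via vinylketene 19 (not isolated), via vinylcyclobutenone 20 (not isolated), via dienylketene 21 (not isolated), via cyclohexadienone 22 (not isolated)
Conditions: 18 (1.2 equiv), degassed toluene (0.5 M), sealed vessel, 80 °C, then 110 °C if conversion stalls
Reagents that add atoms: none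
Why: Heat opens cyclobutenone 7 in a reversible 4π electrocyclic step to vinylketene 19, whose ketene C=C bond adds the electron-rich alkyne 18 in a [2+2] cycloaddition to give 20 (new bonds C2–C3 and C4–C5); a second 4π opening gives dienylketene 21, which closes ring A by a thermal disrotatory 6π electrocyclisation (bond C1–C2) to cyclohexadienone 22, and tautomerisation gives the phenol. This is the Danheiser benzannulation of a cyclobutenone with a heteroatom-substituted alkyne, the established route to resorcinol monosilyl ethers. The step needs one selectivity, the orientation in which alkyne and ketene combine: the oxygen-bearing alkyne carbon is the electron-poor end and the side-chain-bearing carbon the electron-rich end, so the latter bonds to the ketene carbonyl carbon and the side chain ends up on C3 between the C2 hydroxyl and the C4 siloxy group, while the prenyl and methoxy carbons of 7 become C5 and C6 and C1 stays unsubstituted. No lasting stereocentre is formed, since the quaternary carbon of 20 is lost on ring opening, and the (R) centre lies beside a silyl-protected carbinol that cannot enolise. Because the opening of 7 is reversible, slow capture by the hindered alkyne should return cyclobutenone and not consume the ketene.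

Step 9
Reactants: 23 5-methoxy-4-(3-methylbut-2-enyl)-2-[(2R)-2-methyl-1-(triethylsilyloxy)butyl]-3-(triisopropylsilyloxy)phenol
Product: 24 1-methoxy-2-(3-methylbut-2-enyl)-4-[(2R)-2-methyl-1-(triethylsilyloxy)butyl]-3,5-bis(triisopropylsilyloxy)benzene
Conditions: i-Pr3SiOTf (1.2 equiv), 2,6-lutidine, CH2Cl2, −78 to 0 °C
Reagents that add atoms: triisopropylsilyl trifluoromethanesulfonate, CC(C)[Si](C(C)C)(C(C)C)OS(=O)(=O)C(F)(F)F
Why: Base-buffered silyl triflate silylation caps the C2 phenol, so that the electron-rich ring has no free hydroxyl during the later periodinane oxidation and no ortho-hydroxybenzylic ether remains.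

Step 10
Reactants: 24 1-methoxy-2-(3-methylbut-2-enyl)-4-[(2R)-2-methyl-1-(triethylsilyloxy)butyl]-3,5-bis(triisopropylsilyloxy)benzene
Product: 25 (2R)-1-[4-methoxy-3-(3-methylbut-2-enyl)-2,6-bis(triisopropylsilyloxy)phenyl]-2-methylbutan-1-ol
Conditions: HF·pyridine, excess pyridine, THF, 0 °C
Reagents that add atoms: none
Why: Pyridine-buffered HF removes the small alkyl triethylsilyl ether much faster than aryl triisopropylsilyl ethers, which resist acidic fluoride, and the medium is too weakly acidic to ionise the electron-rich benzylic carbinol.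

Step 11
Reactants: 25 (2R)-1-[4-methoxy-3-(3-methylbut-2-enyl)-2,6-bis(triisopropylsilyloxy)phenyl]-2-methylbutan-1-ol
Product: 26 (2R)-1-[4-methoxy-3-(3-methylbut-2-enyl)-2,6-bis(triisopropylsilyloxy)phenyl]-2-methylbutan-1-one
Conditions: Dess–Martin periodinane (1.5 equiv), NaHCO3, CH2Cl2, 0 °C to rt
Reagents that add atoms: none
Why: Dess–Martin oxidation of a hindered secondary benzylic alcohol runs under buffered, nearly neutral conditions that should neither enolise the new α-branched ketone nor touch the prenyl alkene, and both phenols are masked so no quinone can form.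

Step 12
Reactants: 26 (2R)-1-[4-methoxy-3-(3-methylbut-2-enyl)-2,6-bis(triisopropylsilyloxy)phenyl]-2-methylbutan-1-one
Product: 27 (2R)-1-[2,6-dihydroxy-4-methoxy-3-(3-methylbut-2-enyl)phenyl]-2-methylbutan-1-one
Conditions: Bu4NF (2.5 equiv), AcOH (2.5 equiv), THF, 0 °C
Reagents that add atoms: none
Why: Fluoride cleaves aryl silyl ethers rapidly, and the acetic acid buffer protonates the phenoxides at once, so the stereocentre next to the ketone is not exposed to base.

Step 13
Reactants: 28 methyl 3-oxopentanoate; 29 N-methoxy-N-methylpropanamide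
Product: 32 methyl 4-methyl-3,5-dioxoheptanoate, via dianion 30 (not isolated), via tetrahedral adduct 31 (not isolated)
Conditions: NaH (1.1 equiv), THF, 0 °C; n-BuLi (1.05 equiv), 0 °C; 29 (0.8 equiv), −78 to 0 °C; aq. HCl work-up
Reagents that add atoms: none
Why: The β-keto ester dianion is acylated at its more reactive γ-carbon, and the chelated Weinreb adduct prevents further addition until work-up.

Step 14
Reactants: 32 methyl 4-methyl-3,5-dioxoheptanoate
Product: 33 6-ethyl-4-hydroxy-5-methyl-2H-pyran-2-one
Conditions: DBU, toluene, reflux; then aq. HCl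
Reagents that add atoms: none
Why: Base-mediated lactonisation of a 3,5-dioxo ester, in which the C5 enolate oxygen attacks the ester carbonyl with loss of methanol, is the standard closure of the 4-hydroxy-2-pyrone ring (ring B).

Step 15
Reactants: 33 6-ethyl-4-hydroxy-5-methyl-2H-pyran-2-one; 27 (2R)-1-[2,6-dihydroxy-4-methoxy-3-(3-methylbut-2-enyl)phenyl]-2-methylbutan-1-one
Product: 36 3-[[2,4-dihydroxy-6-methoxy-3-[(2R)-2-methylbutanoyl]-5-(3-methylbut-2-enyl)phenyl]methyl]-6-ethyl-4-hydroxy-5-methyl-2H-pyran-2-one, via Mannich base 34 (not isolated), via methylidenepyrandione 35 (not isolated)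
Conditions: 33 (1.5 equiv), CH2=NMe2+ I− (1.5 equiv), MeCN, rt; then 27 (1.0 equiv), 50 °C
Reagents that add atoms: dimethylmethylideneammonium iodide, C=[N+](C)C.[I-]
Why: Mannich aminomethylation of the pyrone at C3, loss of dimethylamine to the 3-methylidene-2,4-dione and conjugate addition of ring A through C1 (its only unsubstituted carbon, activated by the ortho hydroxyl and methoxy groups) is the known way to methylene-bridged acylphloroglucinol–pyrone dimers; any O-alkylation is reversible, and the mild conditions should leave the stereocentre intact.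

**Compound list**

1 | 2-chloro-1,1-dimethoxyethane (chloroacetaldehyde dimethyl acetal) | COC(CCl)OC | starting material
2 | 1-bromo-3-methylbut-2-ene (prenyl bromide) | CC(C)=CCBr | starting material
3 | lithium methoxyacetylide | [Li]C#COC | intermediate (not isolated)
4 | 1-methoxy-5-methylhex-4-en-1-yne | COC#CCC=C(C)C | intermediate
5 | acetone | CC(C)=O | starting material
6 | ketene | C=C=O | intermediate (not isolated)
7 | 3-methoxy-2-(3-methylbut-2-enyl)cyclobut-2-en-1-one | O=C1CC(OC)=C1CC=C(C)C | intermediate
8 | (R)-2-methylbutanoic acid | OC(=O)[C@H](C)CC | starting material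
9 | (2R)-1-(imidazol-1-yl)-2-methylbutan-1-one | O=C([C@H](C)CC)n1ccnc1 | intermediate (not isolated)
10 | (2R)-N-methoxy-N,2-dimethylbutanamide | CON(C)C(=O)[C@H](C)CC | intermediate
11 | ethynylmagnesium bromide | C#C[Mg]Br | starting material
12 | bromomagnesium (4R)-3-[methoxy(methyl)amino]-4-methylhex-1-yn-3-olate (C3 unassigned) | C#CC(O[Mg]Br)(N(C)OC)[C@H](C)CC | intermediate (not isolated)
13 | (4R)-4-methylhex-1-yn-3-one | C#CC(=O)[C@H](C)CC | intermediate
14 | (4R)-4-methylhex-1-yn-3-ol (both C3 epimers) | C#CC(O)[C@H](C)CC | intermediate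
15 | (4R)-4-methyl-3-(triethylsilyloxy)hex-1-yne (both C3 epimers) | C#CC(O[Si](CC)(CC)CC)[C@H](C)CC | intermediate
16 | lithium (4R)-4-methyl-3-(triethylsilyloxy)hex-1-yn-1-ide | [Li]C#CC(O[Si](CC)(CC)CC)[C@H](C)CC | intermediate (not isolated)
17 | lithium (4R)-4-methyl-3-(triethylsilyloxy)hex-1-yn-1-olate | [Li]OC#CC(O[Si](CC)(CC)CC)[C@H](C)CC | intermediate (not isolated)
18 | (4R)-4-methyl-3-(triethylsilyloxy)-1-(triisopropylsilyloxy)hex-1-yne (both C3 epimers) | CC(C)[Si](C(C)C)(C(C)C)OC#CC(O[Si](CC)(CC)CC)[C@H](C)CC | intermediate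
19 | 3-methoxy-2-(3-methylbut-2-enyl)buta-1,3-dien-1-one | O=C=C(CC=C(C)C)C(OC)=C | intermediate (not isolated)
20 | 4-(1-methoxyethenyl)-4-(3-methylbut-2-enyl)-2-[(2R)-2-methyl-1-(triethylsilyloxy)butyl]-3-(triisopropylsilyloxy)cyclobut-2-en-1-one | O=C1C(C(O[Si](CC)(CC)CC)[C@H](C)CC)=C(O[Si](C(C)C)(C(C)C)C(C)C)C1(CC=C(C)C)C(OC)=C | intermediate (not isolated)
21 | 5-methoxy-4-(3-methylbut-2-enyl)-2-[(2R)-2-methyl-1-(triethylsilyloxy)butyl]-3-(triisopropylsilyloxy)hexa-1,3,5-trien-1-one | O=C=C(C(O[Si](CC)(CC)CC)[C@H](C)CC)C(O[Si](C(C)C)(C(C)C)C(C)C)=C(CC=C(C)C)C(OC)=C | intermediate (not isolated)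
22 | 5-methoxy-4-(3-methylbut-2-enyl)-2-[(2R)-2-methyl-1-(triethylsilyloxy)butyl]-3-(triisopropylsilyloxy)cyclohexa-2,4-dien-1-one | O=C1CC(OC)=C(CC=C(C)C)C(O[Si](C(C)C)(C(C)C)C(C)C)=C1C(O[Si](CC)(CC)CC)[C@H](C)CC | intermediate (not isolated)
23 | 5-methoxy-4-(3-methylbut-2-enyl)-2-[(2R)-2-methyl-1-(triethylsilyloxy)butyl]-3-(triisopropylsilyloxy)phenol (both carbinol epimers) | Oc1cc(OC)c(CC=C(C)C)c(O[Si](C(C)C)(C(C)C)C(C)C)c1C(O[Si](CC)(CC)CC)[C@H](C)CC | intermediate
24 | 1-methoxy-2-(3-methylbut-2-enyl)-4-[(2R)-2-methyl-1-(triethylsilyloxy)butyl]-3,5-bis(triisopropylsilyloxy)benzene | COc1cc(O[Si](C(C)C)(C(C)C)C(C)C)c(C(O[Si](CC)(CC)CC)[C@H](C)CC)c(O[Si](C(C)C)(C(C)C)C(C)C)c1CC=C(C)C | intermediate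
25 | (2R)-1-[4-methoxy-3-(3-methylbut-2-enyl)-2,6-bis(triisopropylsilyloxy)phenyl]-2-methylbutan-1-ol (both C1 epimers) | COc1cc(O[Si](C(C)C)(C(C)C)C(C)C)c(C(O)[C@H](C)CC)c(O[Si](C(C)C)(C(C)C)C(C)C)c1CC=C(C)C | intermediate
26 | (2R)-1-[4-methoxy-3-(3-methylbut-2-enyl)-2,6-bis(triisopropylsilyloxy)phenyl]-2-methylbutan-1-one | COc1cc(O[Si](C(C)C)(C(C)C)C(C)C)c(C(=O)[C@H](C)CC)c(O[Si](C(C)C)(C(C)C)C(C)C)c1CC=C(C)C | intermediate
27 | (2R)-1-[2,6-dihydroxy-4-methoxy-3-(3-methylbut-2-enyl)phenyl]-2-methylbutan-1-one | COc1cc(O)c(C(=O)[C@H](C)CC)c(O)c1CC=C(C)C | intermediate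
28 | methyl 3-oxopentanoate | CCC(=O)CC(=O)OC | starting material
29 | N-methoxy-N-methylpropanamide | CCC(=O)N(C)OC | starting material
30 | sodium lithium dianion of methyl 3-oxopentanoate | CC=C(O[Li])C=C(O[Na])OC | intermediate (not isolated)
31 | lithium sodium salt of methyl 5-hydroxy-5-[methoxy(methyl)amino]-4-methyl-3-oxoheptanoate | CCC(O[Li])(N(C)OC)C(C)C(=O)C=C(O[Na])OC | intermediate (not isolated)
32 | methyl 4-methyl-3,5-dioxoheptanoate | CCC(=O)C(C)C(=O)CC(=O)OC | intermediate
33 | 6-ethyl-4-hydroxy-5-methyl-2H-pyran-2-one | CCc1oc(=O)cc(O)c1C | intermediate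
34 | 3-[(dimethylamino)methyl]-6-ethyl-4-hydroxy-5-methyl-2H-pyran-2-one | CCc1oc(=O)c(CN(C)C)c(O)c1C | intermediate (not isolated)
35 | 6-ethyl-5-methyl-3-methylidenepyran-2,4-dione | CCC1=C(C)C(=O)C(=C)C(=O)O1 | intermediate (not isolated)
36 | 3-[[2,4-dihydroxy-6-methoxy-3-[(2R)-2-methylbutanoyl]-5-(3-methylbut-2-enyl)phenyl]methyl]-6-ethyl-4-hydroxy-5-methyl-2H-pyran-2-one | CCc1oc(=O)c(Cc2c(O)c(C(=O)[C@H](C)CC)c(O)c(CC=C(C)C)c2OC)c(O)c1C | target

**Count**

Total steps: 15. Longest linear sequence: 11 steps (steps 3 to 12 and step 15, from acid 8).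

**Steps most likely to fail**

Step 8. Capture of vinylketene 19 may be slow, because the alkyne carbon that must bond to the ketene carbon carries a branched, siloxy-substituted group; ketene oligomerisation and acylation of the product phenol would then compete. On prolonged heating the ortho-hydroxybenzylic silyl ether of 23 may also lose triethylsilanol (ortho-quinone methide formation and hydrogen shift), which would erase the stereocentre.

The fallback exchanges the roles of the two partners. It sets out from 18 and comes back at 24.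
- 18 is treated with ketene 6 as in step 2, the known [2+2] addition of a siloxyalkyne to ketene, where the crowded carbon bonds to the small parent ketene. This should give 2-[(2R)-2-methyl-1-(triethylsilyloxy)butyl]-3-(triisopropylsilyloxy)cyclobut-2-en-1-one F1.
- 2 is coupled with 11 (catalytic CuCl, THF) to 5-methylhex-4-en-1-yne F2, which is oxidised and silylated as in step 7 to 5-methyl-1-(triisopropylsilyloxy)hex-4-en-1-yne F3.
- Heating F1 with the unhindered alkyne F3 in toluene should give, by the same pericyclic cascade, 2-(3-methylbut-2-enyl)-4-[(2R)-2-methyl-1-(triethylsilyloxy)butyl]-3,5-bis(triisopropylsilyloxy)phenol F4. Here ring A is closed through C5–C6, C3–C4 and C6–C1, and the free hydroxyl lies on C6 next to the prenyl group, not next to the carbinol, so no ortho-quinone methide path exists.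
- O-methylation of F4 (MeI, K2CO3, acetone) gives 24.

Step 10. The carbinol carbon is flanked by two ortho oxygens and has a para methoxy group, so even weakly acidic fluoride may ionise it; this would lead to solvolysis or to elimination towards the neighbouring stereocentre. Discrimination between the triethylsilyl ether and the aryl triisopropylsilyl ethers may also be incomplete.

The fallback avoids acid and sets out from 24. All three silyl groups are removed with acetic acid-buffered Bu4NF in THF at 0 °C to give 2-[(2R)-1-hydroxy-2-methylbutyl]-5-methoxy-4-(3-methylbut-2-enyl)benzene-1,3-diol F5, which is used at once. Only its two phenols are then silylated with i-Pr3SiCl and imidazole in DMF, a reagent that does not react with the hindered secondary benzylic alcohol. The route is rejoined at 25.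

Step 15. The methylidene intermediate 35 may be intercepted by unreacted pyrone (bis-pyrone methane formation) faster than by the crowded ring A carbon. Extended warming with the liberated amine could also start to epimerise the centre next to the ketone.

The fallback reverses the electrophile and sets out from 27.
- 27 is aminomethylated at C1 with dimethylmethylideneammonium iodide (CH2Cl2, rt, NaHCO3 work-up) to (2R)-1-[3-[(dimethylamino)methyl]-2,6-dihydroxy-4-methoxy-5-(3-methylbut-2-enyl)phenyl]-2-methylbutan-1-one F6.
- Quaternisation with MeI gives the trimethylammonium iodide F7.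
- Gentle warming of F7 with the sodium salt of 33 in MeCN expels trimethylamine to form 3-hydroxy-5-methoxy-4-(3-methylbut-2-enyl)-2-[(2R)-2-methylbutanoyl]-6-methylidenecyclohexa-2,4-dien-1-one F8, the ring A ortho-quinone methide. This is trapped by C3 of the pyrone, a known way to use phenolic Mannich base methiodides, and the route is rejoined at 36.

Further compounds
F1 | step 8 | 2-[(2R)-2-methyl-1-(triethylsilyloxy)butyl]-3-(triisopropylsilyloxy)cyclobut-2-en-1-one | O=C1CC(O[Si](C(C)C)(C(C)C)C(C)C)=C1C(O[Si](CC)(CC)CC)[C@H](C)CC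
F2 | step 8 | 5-methylhex-4-en-1-yne | C#CCC=C(C)C
F3 | step 8 | 5-methyl-1-(triisopropylsilyloxy)hex-4-en-1-yne | CC(C)=CCC#CO[Si](C(C)C)(C(C)C)C(C)C
F4 | step 8 | 2-(3-methylbut-2-enyl)-4-[(2R)-2-methyl-1-(triethylsilyloxy)butyl]-3,5-bis(triisopropylsilyloxy)phenol | Oc1cc(O[Si](C(C)C)(C(C)C)C(C)C)c(C(O[Si](CC)(CC)CC)[C@H](C)CC)c(O[Si](C(C)C)(C(C)C)C(C)C)c1CC=C(C)C
F5 | step 10 | 2-[(2R)-1-hydroxy-2-methylbutyl]-5-methoxy-4-(3-methylbut-2-enyl)benzene-1,3-diol | COc1cc(O)c(C(O)[C@H](C)CC)c(O)c1CC=C(C)C
F6 | step 15 | (2R)-1-[3-[(dimethylamino)methyl]-2,6-dihydroxy-4-methoxy-5-(3-methylbut-2-enyl)phenyl]-2-methylbutan-1-one | CN(C)Cc1c(O)c(C(=O)[C@H](C)CC)c(O)c(CC=C(C)C)c1OC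
F7 | step 15 | [2,4-dihydroxy-6-methoxy-3-[(2R)-2-methylbutanoyl]-5-(3-methylbut-2-enyl)phenyl]methyl-trimethylammonium iodide | C[N+](C)(C)Cc1c(O)c(C(=O)[C@H](C)CC)c(O)c(CC=C(C)C)c1OC.[I-]
F8 | step 15 | 3-hydroxy-5-methoxy-4-(3-methylbut-2-enyl)-2-[(2R)-2-methylbutanoyl]-6-methylidenecyclohexa-2,4-dien-1-one | C=C1C(=O)C(C(=O)[C@H](C)CC)=C(O)C(CC=C(C)C)=C1OC
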